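**Plan**
Retrosynthesis (ring numbered C1 carbonyl, C2 hydroxyl, C3 henicosyl, C4 carbonyl, C5 methoxyl, C6 hydrogen): the quinone goes back to its hydroquinone with the C2 oxygen as an isopropyl ether. The ring bond C4–C5 is cut first, then C1–C6 (vinyllithium plus cyclobutenedione), last the C3–chain bond (Grignard reagent plus squarate ester).
Enabling feature: the para carbonyls C1 and C4 split the substituents into two neighbouring pairs. C1–C2(O)–C3(chain)–C4 is a four-carbon squarate unit and C5(OMe)–C6(H) a two-carbon enol ether, the pieces of a 2,3-disubstituted cyclobutenone carrying a 2-methoxyvinyl group on its carbinol carbon.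
Forward: the chain is joined first (C21 Grignard to diisopropyl squarate, acid to the alkylcyclobutenedione), then the C5–C6 unit as (Z)-2-methoxyvinyllithium. The only ring of the target then arises by thermal 4π opening and 6π closure; BCl3 de-isopropylation and air oxidation finish.
Stereochemistry: the target has no stereocentre. The carbinol carbons made on the way are racemic and the Z enol ether geometry comes from bromine–lithium exchange with retention; both are erased on aromatisation.

Key step: step 6

Remark: the hydroxyquinone is treated as the 2-hydroxy-1,4-benzoquinone tautomer of the target SMILES, and all chiral intermediates are racemates.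

**Route**

Step 1
Reactants: 1 henicosan-1-ol
Product: 2 1-bromohenicosane
Conditions: CBr4, PPh3, CH2Cl2, 0 °C → rt
Reagents that add atoms: carbon tetrabromide, BrC(Br)(Br)Br
Why: Appel reaction, in which the primary alcohol is activated as an alkoxyphosphonium ion and displaced by bromide in an SN2 step; the saturated chain offers no competing site.

Step 2
Reactants: 2 1-bromohenicosane; 3 diisopropyl squarate (3,4-di(propan-2-yloxy)cyclobut-3-ene-1,2-dione)
Product: 5 racemic 4-henicosyl-4-hydroxy-2,3-di(propan-2-yloxy)cyclobut-2-en-1-one, via henicosylmagnesium bromide 4 (not isolated)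
Conditions: Mg, I2 (cat.), THF, reflux; then 3, THF, −78 → −20 °C; aq. NH4Cl
Reagents that add atoms: none
Why: Grignard formation and 1,2-addition to one carbonyl of the squarate ester, the standard first stage of the squarate-to-cyclobutenedione sequence; after one addition only a vinylogous ester carbonyl remains, which resists a second addition at low temperature, and the new carbinol carbon forms as the racemate.

Step 3
Reactants: 5 racemic 4-henicosyl-4-hydroxy-2,3-di(propan-2-yloxy)cyclobut-2-en-1-one
Product: 6 3-henicosyl-4-(propan-2-yloxy)cyclobut-3-ene-1,2-dione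
Conditions: 12 M HCl (cat.), CH2Cl2, rt
Reagents that add atoms: water, O
Why: acid-catalysed allylic transposition with hydrolysis, as used for squarate mono-adducts: the tertiary hydroxyl ionises to an alkoxy-stabilised cyclobutenyl cation, water adds at the far isopropoxy-bearing carbon and loss of propan-2-ol unveils the second carbonyl.

Step 4
Reactants: 7 methyl vinyl ether (methoxyethene)
Product: 9 (Z)-1-bromo-2-methoxyethene, via 1,2-dibromo-1-methoxyethane 8 (not isolated)
Conditions: Br2, pentane, −78 °C; then PhNEt2, 95 °C, distil
Reagents that add atoms: bromine, BrBr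
Why: bromine addition to the enol ether followed by amine-mediated dehydrobromination (addition–elimination), in which the α-bromo ether ionises and the proton beside the remaining bromine is lost; the Z isomer, favoured for 1-halo-2-alkoxyethenes, should predominate and is enriched by fractional distillation.

Step 5
Reactants: 9 (Z)-1-bromo-2-methoxyethene; 6 3-henicosyl-4-(propan-2-yloxy)cyclobut-3-ene-1,2-dione
Product: 11 racemic 2-henicosyl-4-hydroxy-4-[(Z)-2-methoxyethenyl]-3-(propan-2-yloxy)cyclobut-2-en-1-one, via [(Z)-2-methoxyethenyl]lithium 10 (not isolated)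
Conditions: n-BuLi, Et2O, −78 °C; then 6, THF, −78 °C; aq. NH4Cl, 0 °C; Et3N-deactivated SiO2
Reagents that add atoms: none
Why: bromine–lithium exchange with retention gives the oxygen-chelated (Z)-2-alkoxyvinyllithium, which adds 1,2 to the carbonyl flanked by the isopropoxy-bearing carbon because the other carbonyl is a deactivated vinylogous ester (the usual regiochemistry of organolithium additions to 3-alkyl-4-alkoxycyclobutenediones); the carbinol carbon forms as the racemate and is erased in step 6.

Step 6
Reactants: 11 racemic 2-henicosyl-4-hydroxy-4-[(Z)-2-methoxyethenyl]-3-(propan-2-yloxy)cyclobut-2-en-1-one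
Product: 14 3-henicosyl-5-methoxy-2-(propan-2-yloxy)benzene-1,4-diol, via dienylketene 12 (not isolated), via cyclohexadienone 13 (not isolated)
Conditions: PhMe (degassed), 110 °C, Ar
Reagents that add atoms: none
Why: Heating opens the cyclobutenone by thermally allowed 4π-conrotatory cleavage of the bond between the ring carbonyl carbon and the carbinol carbon, giving dienylketene 12. The hydroxyl, a strong donor, rotates outward, so the methoxyvinyl group turns inward and lies cis to the ketene-bearing carbon across the new enol double bond; this torquoselectivity is the one selectivity the step needs, and the carbinol oxygen of the substrate secures it. The ketene carbon (future C4) then bonds to the methoxy-bearing vinyl carbon (future C5) in a 6π-disrotatory electrocyclisation that closes the six-membered carbocycle as cyclohexadienone 13, and enolisation of 13 gives the aromatic hydroquinone 14. The closest known reaction type is the thermal ring expansion of 4-alkenyl-4-hydroxycyclobutenones to hydroquinones, the alkenyl counterpart of the Moore rearrangement. No stereocentre is set: the carbinol carbon and the sp3 carbon of 13 are both flattened on aromatisation, and either enol ether geometry would give the same arene. The substitution pattern follows from connectivity alone, since chain and isopropoxyl already sit on the four-membered ring and the methoxyl on the vinyl terminus.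

Step 7
Reactants: 14 3-henicosyl-5-methoxy-2-(propan-2-yloxy)benzene-1,4-diol
Product: 16 3-henicosyl-2-hydroxy-5-methoxycyclohexa-2,5-diene-1,4-dione, via 3-henicosyl-5-methoxybenzene-1,2,4-triol 15 (not isolated)
Conditions: BCl3 (excess), CH2Cl2, −78 → 0 °C; H2O; then air (O2), EtOAc/pH 7 buffer, rt
Reagents that add atoms: none
Why: Lewis-acid ether cleavage followed by autoxidation: BCl3 removes the secondary isopropyl group by an ionising pathway much faster than the methyl group, which would require SN2 attack, and the electron-rich benzene-1,2,4-triol is oxidised by O2 to the 2-hydroxy-1,4-benzoquinone, its stable tautomer.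

**Compound list**
1 | henicosan-1-ol | CCCCCCCCCCCCCCCCCCCCCO | starting material
2 | 1-bromohenicosane | CCCCCCCCCCCCCCCCCCCCCBr | intermediate
3 | diisopropyl squarate (3,4-di(propan-2-yloxy)cyclobut-3-ene-1,2-dione) | CC(C)OC1=C(OC(C)C)C(=O)C1=O | starting material
4 | henicosylmagnesium bromide | CCCCCCCCCCCCCCCCCCCCC[Mg]Br | intermediate
5 | racemic 4-henicosyl-4-hydroxy-2,3-di(propan-2-yloxy)cyclobut-2-en-1-one | CCCCCCCCCCCCCCCCCCCCCC1(O)C(OC(C)C)=C(OC(C)C)C1=O | intermediate
6 | 3-henicosyl-4-(propan-2-yloxy)cyclobut-3-ene-1,2-dione | CCCCCCCCCCCCCCCCCCCCCC1=C(OC(C)C)C(=O)C1=O | intermediate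
7 | methyl vinyl ether (methoxyethene) | COC=C | starting material
8 | racemic 1,2-dibromo-1-methoxyethane | COC(Br)CBr | intermediate
9 | (Z)-1-bromo-2-methoxyethene | CO/C=C\Br | intermediate
10 | [(Z)-2-methoxyethenyl]lithium | CO/C=C\[Li] | intermediate
11 | racemic 2-henicosyl-4-hydroxy-4-[(Z)-2-methoxyethenyl]-3-(propan-2-yloxy)cyclobut-2-en-1-one | CCCCCCCCCCCCCCCCCCCCCC1=C(OC(C)C)C(O)(/C=C\OC)C1=O | intermediate
12 | (3Z,5Z)-2-henicosyl-4-hydroxy-6-methoxy-3-(propan-2-yloxy)hexa-1,3,5-trien-1-one (dienylketene) | CCCCCCCCCCCCCCCCCCCCCC(=C=O)/C(OC(C)C)=C(O)\C=C/OC | intermediate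
13 | racemic 2-henicosyl-4-hydroxy-6-methoxy-3-(propan-2-yloxy)cyclohexa-2,4-dien-1-one | CCCCCCCCCCCCCCCCCCCCCC1=C(OC(C)C)C(O)=CC(OC)C1=O | intermediate
14 | 3-henicosyl-5-methoxy-2-(propan-2-yloxy)benzene-1,4-diol | CCCCCCCCCCCCCCCCCCCCCc1c(OC(C)C)c(O)cc(OC)c1O | intermediate
15 | 3-henicosyl-5-methoxybenzene-1,2,4-triol | CCCCCCCCCCCCCCCCCCCCCc1c(O)c(O)cc(OC)c1O | intermediate
16 | 3-henicosyl-2-hydroxy-5-methoxycyclohexa-2,5-diene-1,4-dione | CCCCCCCCCCCCCCCCCCCCCC1=C(O)C(=O)C=C(OC)C1=O | target

**Count**
Total steps: 7. Longest linear sequence: 6 steps (steps 1, 2, 3, 5, 6, 7 from henicosan-1-ol); step 4 is a one-step side branch that joins at step 5.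

**Steps most likely to fail**

Step 5. The vinyllithium may lose lithium methoxide by β-elimination if the exchange mixture warms. It may also attack the vinylogous ester carbonyl or deprotonate the chain CH2 next to the ring, and the enol ether carbinol may ionise during work-up. The fallback sets out from 6 and returns at 11. Lithium methoxyacetylide F1, generated from 2-chloro-1,1-dimethoxyethane and LiNEt2 (3 equiv) in THF at 0 °C, is added to 6 at −78 °C and quenched with aq. NH4Cl. An acetylide cannot eliminate and is a weaker base, and it should give 2-henicosyl-4-hydroxy-4-(methoxyethynyl)-3-(propan-2-yloxy)cyclobut-2-en-1-one F2 with the same carbonyl selectivity. Semi-hydrogenation of F2 (H2, Pd/CaCO3 poisoned with Pb(OAc)2, quinoline, EtOAc, rt) then delivers the Z enol ether 11 by syn addition of hydrogen, the alkoxyacetylene carbinol route (Arens–van Dorp sequence). The mixture is kept at room temperature so that the alkynyl carbinol does not rearrange.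

Step 6. The inward-pointing methoxyl of the Z enol ether may slow the 6π closure, so that the ketene is lost to capture by the hydroxyl or to oligomerisation. Traces of acid at 110 °C may also ionise the enol ether carbinol before the ring opens. The fallback sets out from 6 and returns at 14, and it introduces the methoxyl after the ring expansion. CH2=CHMgBr (THF, −78 °C; aq. NH4Cl) adds to 6 to give 4-ethenyl-2-henicosyl-4-hydroxy-3-(propan-2-yloxy)cyclobut-2-en-1-one F3. Thermolysis in toluene at 110 °C passes through (3Z)-2-henicosyl-4-hydroxy-3-(propan-2-yloxy)hexa-1,3,5-trien-1-one F4 and 2-henicosyl-4-hydroxy-3-(propan-2-yloxy)cyclohexa-2,4-dien-1-one F5 to 3-henicosyl-2-(propan-2-yloxy)benzene-1,4-diol F6. Ag2O (Et2O, rt) oxidises F6 to 2-henicosyl-3-(propan-2-yloxy)cyclohexa-2,5-diene-1,4-dione F7. Conjugate addition of methanol (ZnCl2, MeOH, air, rt) should go to the ring CH β to the carbonyl that is not part of the vinylogous ester, which is the position needed. The first adduct is 14 itself, reoxidised under the conditions to 3-henicosyl-5-methoxy-2-(propan-2-yloxy)cyclohexa-2,5-diene-1,4-dione F8, and aq. Na2S2O4 reduces F8 back to 14.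

Step 7. BCl3 may over-react and remove the methyl ether as well, or the free, very electron-rich hydroquinone and triol may be lost to uncontrolled autoxidation and oxidative coupling during the open-air stage. The fallback sets out from 14 and returns at 16, and it caps the phenols first. Ac2O and pyridine (DMAP cat.) give 3-henicosyl-5-methoxy-2-(propan-2-yloxy)benzene-1,4-diyl diacetate F9, an air-stable compound that can be purified. BCl3 (CH2Cl2, −78 → 0 °C) removes the isopropyl group to give 3-henicosyl-2-hydroxy-5-methoxybenzene-1,4-diyl diacetate F10. K2CO3 in MeOH under air then cleaves the acetates to triol 15, which oxidises in the same flask to 16, isolated after acidification.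

**Further compounds**
F1 | step 5 | lithium methoxyacetylide ((methoxyethynyl)lithium) | COC#C[Li]
F2 | step 5 | racemic 2-henicosyl-4-hydroxy-4-(methoxyethynyl)-3-(propan-2-yloxy)cyclobut-2-en-1-one | CCCCCCCCCCCCCCCCCCCCCC1=C(OC(C)C)C(O)(C#COC)C1=O
F3 | step 6 | racemic 4-ethenyl-2-henicosyl-4-hydroxy-3-(propan-2-yloxy)cyclobut-2-en-1-one | CCCCCCCCCCCCCCCCCCCCCC1=C(OC(C)C)C(O)(C=C)C1=O
F4 | step 6 | (3Z)-2-henicosyl-4-hydroxy-3-(propan-2-yloxy)hexa-1,3,5-trien-1-one | CCCCCCCCCCCCCCCCCCCCCC(=C=O)/C(OC(C)C)=C(O)\C=C
F5 | step 6 | 2-henicosyl-4-hydroxy-3-(propan-2-yloxy)cyclohexa-2,4-dien-1-one | CCCCCCCCCCCCCCCCCCCCCC1=C(OC(C)C)C(O)=CCC1=O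
F6 | step 6 | 3-henicosyl-2-(propan-2-yloxy)benzene-1,4-diol | CCCCCCCCCCCCCCCCCCCCCc1c(OC(C)C)c(O)ccc1O
F7 | step 6 | 2-henicosyl-3-(propan-2-yloxy)cyclohexa-2,5-diene-1,4-dione | CCCCCCCCCCCCCCCCCCCCCC1=C(OC(C)C)C(=O)C=CC1=O
F8 | step 6 | 3-henicosyl-5-methoxy-2-(propan-2-yloxy)cyclohexa-2,5-diene-1,4-dione | CCCCCCCCCCCCCCCCCCCCCC1=C(OC(C)C)C(=O)C=C(OC)C1=O
F9 | step 7 | 3-henicosyl-5-methoxy-2-(propan-2-yloxy)benzene-1,4-diyl diacetate | CCCCCCCCCCCCCCCCCCCCCc1c(OC(C)C)c(OC(C)=O)cc(OC)c1OC(C)=O
F10 | step 7 | 3-henicosyl-2-hydroxy-5-methoxybenzene-1,4-diyl diacetate | CCCCCCCCCCCCCCCCCCCCCc1c(O)c(OC(C)=O)cc(OC)c1OC(C)=O
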